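**Plan** (drimane numbering: ring A = C1–C5, C10; ring B = C5–C10; C11 on C9, C12 on C8)

- Retrosynthesis: the C6 ester, the C9 ether and the C12 acetal are removed first; ring B is then cut at C7–C8 and C9–C10. This leaves methyl ketone 3 (ring A with C5, C6, C7, C10) and bromobutenolide 6 (C12, C8, C9, C11).
- Enabling feature: at the C6-ketone level ring B is the ring-closed valence isomer of the 3-oxidohexatriene C10=C5–C6(O–)=C7–C8=C9. Both triene ends sit in rings: C10 in ring A, C9 in the lactol ring that the C11 acid and C12 aldehyde form through oxygen.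
- Forward: ring A is bought (β-cyclocitral) and the butenolide comes from mucobromic acid. Step 5 joins them (C7–C8) and closes ring B (C9–C10). C6 reduction, acylation and one acid step then free the C9–OH, the C11 acid and the C12 aldehyde.
- Stereochemistry: the menthyl acetal at C12 (removed at the end) fixes the face of the ring closure and so the absolute configuration at C9 and C10. Orbital symmetry and the two ring-locked triene ends fix the C9/C10 relationship. C5 follows by protonation to the trans fusion and C6 by α-face hydride delivery.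

Key step: step 5

Remark: the C12 aldehyde and C11 acid of the target are held cis on C8/C9 and equilibrate with the ring-closed 12-hydroxy-11,12-olide; the last step is taken to give this tautomeric pair, written as the open aldehyde acid.

Step 1
Reactants: 1 β-cyclocitral (2,6,6-trimethylcyclohex-1-ene-1-carbaldehyde)
Product: 2 1-(2,6,6-trimethylcyclohex-1-en-1-yl)ethan-1-ol (racemic)
Conditions: MeMgBr, Et2O, 0 °C → rt; aq. NH4Cl
Reagents that add atoms: methylmagnesium bromide, C[Mg]Br
Why: Grignard 1,2-addition to the hindered enal should give the secondary allylic alcohol, whose stereocentre is removed in step 2.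

Step 2
Reactants: 2 1-(2,6,6-trimethylcyclohex-1-en-1-yl)ethan-1-ol
Product: 3 1-(2,6,6-trimethylcyclohex-1-en-1-yl)ethan-1-one
Conditions: Dess–Martin periodinane, CH2Cl2, 0 °C → rt
Reagents that add atoms: none
Why: Dess–Martin oxidation of the secondary allylic alcohol should give the methyl ketone without touching the tetrasubstituted alkene.

Step 3
Reactants: 4 mucobromic acid (3,4-dibromo-5-hydroxyfuran-2(5H)-one)
Product: 5 4-bromo-5-hydroxy-3-[(4-methoxybenzyl)oxy]furan-2(5H)-one (racemic lactol)
Conditions: 4-MeOC6H4CH2OH (1.0 equiv), NaH (2.1 equiv), THF, 0 °C → rt; then aq. HCl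
Reagents that add atoms: 4-methoxybenzyl alcohol, COc1ccc(CO)cc1
Why: nucleophilic vinylic substitution (conjugate addition–elimination): in base 4 is the ring-opened (Z)-2,3-dibromo-4-oxobut-2-enoate whose only acceptor is the aldehyde, so the alkoxide should add at the carbon β to it (C3 of the furanone) and expel that bromide, and acidification re-closes the lactol.

Step 4
Reactants: 5 4-bromo-5-hydroxy-3-[(4-methoxybenzyl)oxy]furan-2(5H)-one
Product: 6 (5R)-4-bromo-3-[(4-methoxybenzyl)oxy]-5-{[(1R,2S,5R)-2-isopropyl-5-methylcyclohexyl]oxy}furan-2(5H)-one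
Conditions: (1R,2S,5R)-(−)-menthol, camphorsulfonic acid (cat.), PhMe, 4 Å molecular sieves, 60 °C; crystallisation
Reagents that add atoms: (1R,2S,5R)-menthol, CC(C)[C@@H]1CC[C@@H](C)C[C@H]1O
Why: acid-catalysed acetalisation of the lactol through its acyl-oxocarbenium ion installs the menthyl auxiliary; the acetal centre equilibrates under the conditions, so the (5R) epimer is taken on and the remainder can be re-equilibrated.

Step 5
Reactants: 3 1-(2,6,6-trimethylcyclohex-1-en-1-yl)ethan-1-one; 6 (5R)-bromobutenolide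
Product: 11 (3R,5aS,9aS,9bR)-9b-[(4-methoxybenzyl)oxy]-3-[(1R,2S,5R)-menthyloxy]-6,6,9a-trimethyl-5a,6,7,8,9,9a-hexahydronaphtho[1,2-c]furan-1,5(3H,9bH)-dione (6-oxo-9β-(4-methoxybenzyloxy)drim-7-en-11,12-olide 12-menthyl acetal), via lithium dienolate 7 (not isolated), via substitution product 8 (not isolated), via lithium trienolate 9 (not isolated), via ring-closed lithium enolate 10 (not isolated)
Conditions: 3 (2.1 equiv), LiN(SiMe3)2 (2.05 equiv), THF, −78 °C; 6 (1.0 equiv), −78 → 0 °C; then 45 °C; AcOH, 0 °C
Reagents that add atoms: none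
Why: Proposed new method: lithium dienolate 7 adds to C4 of bromobutenolide 6 and expels bromide (conjugate addition–elimination, the known vinylic substitution of 4-halofuran-2(5H)-ones by carbon nucleophiles), which makes the C7–C8 bond, and a second equivalent of 7 deprotonates the doubly activated C7 methylene of 8 to the 3-oxidohexatriene 9 (C10=C5–C6(OLi)=C7–C8=C9). Ring B then closes by a thermally allowed disrotatory 6π electrocyclisation of 9, which is at the same time a 6-endo-trig vinylogous Michael addition of the lactone dienolate carbon C9 to the enone β-carbon C10 (C9–C10 bond); the closest known reaction types are the anion-accelerated electrocyclisation of hexatrienes and the double Michael annulation of cross-conjugated ketone dienolates, neither shown for a triene with two fully substituted termini. Both termini are locked in rings, so the methyl group is the inside substituent on C10 (C1 is tied to C4 through ring A) and the ether oxygen is the inside substituent on C9 (C11 is tied to C12 through the lactone): disrotation must therefore put the C9 oxygen and the C10 methyl on the same face and C11 on the opposite one, which is the relative configuration of the target. The absolute sense is set by the C12 acetal, because the cyclohexenyl terminus should swing onto the butenolide face opposite the menthyloxy group. C5 is set on quenching enolate 10 by protonation opposite the axial C10 methyl and is in any case epimerisable to the more stable trans ring fusion, being α to the C6 ketone. The step needs C-attack at C4 of 6 rather than carbonyl addition or γ-deprotonation (served by the soft ketone enolate at low temperature with no free amide base present) and closure at C10 rather than C5 (the 5-exo alternative would be an anti-Michael addition), while the mobile geometry of the delocalised anion 9 lets the reactive U-shaped form be reached.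

Step 6
Reactants: 11 tricyclic enone acetal
Product: 12 (3R,5R,5aS,9aS,9bR)-5-hydroxy-9b-[(4-methoxybenzyl)oxy]-3-[(1R,2S,5R)-menthyloxy]-6,6,9a-trimethyl-5,5a,6,7,8,9,9a,9b-octahydronaphtho[1,2-c]furan-1(3H)-one (the 6β-alcohol)
Conditions: NaBH4, CeCl3·7H2O, MeOH–THF, −78 → −40 °C
Reagents that add atoms: none
Why: Luche 1,2-reduction should deliver hydride to the enone from the α face, since the β face is blocked by the axial C10 methyl and the 4β-methyl, and so set the axial 6β-alcohol while the lactone acetal is left alone at low temperature.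

Step 7
Reactants: 13 (2E,4E)-hexa-2,4-dienal (sorbaldehyde)
Product: 14 (2E,4E,6E)-octa-2,4,6-trienoic acid
Conditions: malonic acid, pyridine, piperidine (cat.), 90 °C
Reagents that add atoms: malonic acid, OC(=O)CC(=O)O
Why: Knoevenagel–Doebner condensation with decarboxylation should extend the dienal to the all-E trienoic acid.

Step 8
Reactants: 14 (2E,4E,6E)-octa-2,4,6-trienoic acid; 12 the 6β-alcohol
Product: 16 6β-[(2E,4E,6E)-octa-2,4,6-trienoyl] ester of 12, via mixed anhydride 15 (not isolated)
Conditions: 14, 2,4,6-Cl3C6H2COCl, Et3N, PhMe, rt; then 12, DMAP, rt → 40 °C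
Reagents that add atoms: none
Why: Yamaguchi esterification through the acylpyridinium ion should acylate the hindered axial secondary alcohol; the C9 oxygen is blocked as its ether and no stereocentre is touched.

Step 9
Reactants: 16 the protected trienoate
Product: 18 (5S,6R,9R,10S)-9-hydroxy-6-[(2E,4E,6E)-octa-2,4,6-trienoyloxy]-12-oxodrim-7-en-11-oic acid (target), via lactol 17 (not isolated)
Conditions: CF3CO2H–H2O–CH2Cl2, anisole, 0 °C → rt
Reagents that add atoms: water, O
Why: acidolysis should cleave the tertiary 4-methoxybenzyl ether (cation trapped by anisole) and hydrolyse the menthyl acetal through its allylic oxocarbenium ion to lactol 17, the ring tautomer of aldehyde acid 18.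

**Compound list**

1 | β-cyclocitral | O=CC1=C(C)CCCC1(C)C | starting material
2 | 1-(2,6,6-trimethylcyclohex-1-en-1-yl)ethan-1-ol (racemic) | CC(O)C1=C(C)CCCC1(C)C | intermediate
3 | 1-(2,6,6-trimethylcyclohex-1-en-1-yl)ethan-1-one | CC(=O)C1=C(C)CCCC1(C)C | intermediate
4 | mucobromic acid | O=C1OC(O)C(Br)=C1Br | starting material
5 | 4-bromo-5-hydroxy-3-[(4-methoxybenzyl)oxy]furan-2(5H)-one (racemic) | O=C1OC(O)C(Br)=C1OCc1ccc(OC)cc1 | intermediate
6 | (5R)-4-bromo-3-[(4-methoxybenzyl)oxy]-5-[(1R,2S,5R)-menthyloxy]furan-2(5H)-one | O=C1O[C@@H](O[C@@H]2C[C@H](C)CC[C@H]2C(C)C)C(Br)=C1OCc1ccc(OC)cc1 | intermediate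
7 | lithium 1-(2,6,6-trimethylcyclohex-1-en-1-yl)ethen-1-olate | [Li+].[O-]C(=C)C1=C(C)CCCC1(C)C | intermediate
8 | (5R)-3-[(4-methoxybenzyl)oxy]-5-[(1R,2S,5R)-menthyloxy]-4-[2-oxo-2-(2,6,6-trimethylcyclohex-1-en-1-yl)ethyl]furan-2(5H)-one | O=C1O[C@@H](O[C@@H]2C[C@H](C)CC[C@H]2C(C)C)C(CC(=O)C2=C(C)CCCC2(C)C)=C1OCc1ccc(OC)cc1 | intermediate
9 | lithium trienolate of 8 (C6 enolate, C6=C7 geometry mobile) | O=C1O[C@@H](O[C@@H]2C[C@H](C)CC[C@H]2C(C)C)C(C=C([O-])C2=C(C)CCCC2(C)C)=C1OCc1ccc(OC)cc1.[Li+] | intermediate
10 | ring-closed lithium C5=C6 enolate of 11 | [Li+].[O-]C=1C=C3[C@@](OCc4ccc(OC)cc4)(C(=O)O[C@H]3O[C@@H]4C[C@H](C)CC[C@H]4C(C)C)[C@@]2(C)CCCC(C)(C)C=12 | intermediate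
11 | 6-oxo-9β-(4-methoxybenzyloxy)drim-7-en-11,12-olide (12R)-menthyl acetal | O=C1C=C3[C@@](OCc4ccc(OC)cc4)(C(=O)O[C@H]3O[C@@H]4C[C@H](C)CC[C@H]4C(C)C)[C@@]2(C)CCCC(C)(C)[C@H]12 | intermediate
12 | 6β-hydroxy-9β-(4-methoxybenzyloxy)drim-7-en-11,12-olide (12R)-menthyl acetal | O[C@@H]1C=C3[C@@](OCc4ccc(OC)cc4)(C(=O)O[C@H]3O[C@@H]4C[C@H](C)CC[C@H]4C(C)C)[C@@]2(C)CCCC(C)(C)[C@H]12 | intermediate
13 | (2E,4E)-hexa-2,4-dienal | C/C=C/C=C/C=O | starting material
14 | (2E,4E,6E)-octa-2,4,6-trienoic acid | C/C=C/C=C/C=C/C(=O)O | intermediate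
15 | (2E,4E,6E)-octa-2,4,6-trienoic 2,4,6-trichlorobenzoic anhydride | C/C=C/C=C/C=C/C(=O)OC(=O)c1c(Cl)cc(Cl)cc1Cl | intermediate
16 | 6β-[(2E,4E,6E)-octa-2,4,6-trienoyloxy]-9β-(4-methoxybenzyloxy)drim-7-en-11,12-olide (12R)-menthyl acetal | C/C=C/C=C/C=C/C(=O)O[C@@H]1C=C3[C@@](OCc4ccc(OC)cc4)(C(=O)O[C@H]3O[C@@H]4C[C@H](C)CC[C@H]4C(C)C)[C@@]2(C)CCCC(C)(C)[C@H]12 | intermediate
17 | 9β,12-dihydroxy-6β-[(2E,4E,6E)-octa-2,4,6-trienoyloxy]drim-7-en-11,12-olide (lactol, both C12 anomers) | C/C=C/C=C/C=C/C(=O)O[C@@H]1C=C3[C@@](O)(C(=O)OC3O)[C@@]2(C)CCCC(C)(C)[C@H]12 | intermediate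
18 | (5S,6R,9R,10S)-9-hydroxy-6-[(2E,4E,6E)-octa-2,4,6-trienoyloxy]-12-oxodrim-7-en-11-oic acid (5α-H, 6β-acyloxy, 9β-OH, 9α-CO2H, 10β-CH3) | C/C=C/C=C/C=C/C(=O)O[C@@H]1C=C(C=O)[C@@](O)(C(=O)O)[C@@]2(C)CCCC(C)(C)[C@H]12 | target

**Totals.** Total step count: 9. Longest linear sequence: 6 steps (1, 2, 5, 6, 8, 9, or equally 3, 4, 5, 6, 8, 9).

**Steps most likely to fail**

1. Step 5 (Proposed new method). The stabilised trienolate 9 may fail to close, because the bond between two fully substituted carbons forms slowly or reversibly. The acetal centre may also epimerise by γ-deprotonation before closure and erode facial control, or the enolate may add to the lactone carbonyl. The fallback sets out from 3 and 6 and comes back at 11, using known reaction types. Ketone 3 would be silylated (t-BuMe2SiOSO2CF3, Et3N) to the 2-silyloxydiene tert-butyldimethyl{[1-(2,6,6-trimethylcyclohex-1-en-1-yl)ethenyl]oxy}silane F1. Compound 6 would be hydrodebrominated (Bu3SnH, cat. Pd(PPh3)4) to (5R)-3-[(4-methoxybenzyl)oxy]-5-menthyloxyfuran-2(5H)-one F2. A high-pressure Diels–Alder reaction of F1 with F2, endo and anti to the menthyloxy group, would form the same two bonds and give the silyl enol ether cycloadduct F3. Fluoride cleavage (Bu4NF, AcOH) would give the saturated trans-fused ketone F4. Dehydrogenation with 2-iodoxybenzoic acid, for which enolisation towards C7 is the only one that can give an enone, would return to 11.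

2. Step 3. Substitution may occur at the other vinylic carbon, or twice. The fallback sets out from 4 and comes back at 8, which then takes the second half of step 5 (deprotonation and closure). Compound 4 would first be acetalised with (−)-menthol to the ring-closed (5R)-3,4-dibromo-5-menthyloxyfuran-2(5H)-one F5. Its C4–Br bond, the more reactive one in the ring-closed form, would be coupled under Pd(PPh3)4 catalysis with silyl enol ether F1 in the presence of Bu3SnF (tin-enolate coupling) to give the 3-bromo ketone F6. The remaining C3–Br bond would be etherified with 4-methoxybenzyl alcohol (CuI, 1,10-phenanthroline, Cs2CO3) to give 8.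

3. Step 8. Acylation of the hindered axial 6β-alcohol may be incomplete, or elimination may compete. The fallback sets out from 12 and comes back at 16 by building the trienoate on the molecule. Compound 12 would be esterified with the small diethylphosphonoacetic acid (dicyclohexylcarbodiimide, cat. DMAP) to phosphonoacetate F7. Horner–Wadsworth–Emmons olefination of F7 with sorbaldehyde 13 (LiCl, DBU, MeCN) would give 16.

Further compounds
F1 | step 5 | tert-butyldimethyl{[1-(2,6,6-trimethylcyclohex-1-en-1-yl)ethenyl]oxy}silane | C=C(O[Si](C)(C)C(C)(C)C)C1=C(C)CCCC1(C)C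
F2 | step 5 | (5R)-3-[(4-methoxybenzyl)oxy]-5-[(1R,2S,5R)-menthyloxy]furan-2(5H)-one | O=C1O[C@@H](O[C@@H]2C[C@H](C)CC[C@H]2C(C)C)C=C1OCc1ccc(OC)cc1
F3 | step 5 | endo cycloadduct, C5=C6 tert-butyldimethylsilyl enol ether of F4 | CC(C)(C)[Si](C)(C)OC=1C[C@@H]3[C@@](OCc4ccc(OC)cc4)(C(=O)O[C@H]3O[C@@H]4C[C@H](C)CC[C@H]4C(C)C)[C@@]2(C)CCCC(C)(C)C=12
F4 | step 5 | 7,8-dihydro-11 (8β-H, cis-fused lactone, trans-fused decalin) | O=C1C[C@@H]3[C@@](OCc4ccc(OC)cc4)(C(=O)O[C@H]3O[C@@H]4C[C@H](C)CC[C@H]4C(C)C)[C@@]2(C)CCCC(C)(C)[C@H]12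
F5 | step 3 | (5R)-3,4-dibromo-5-[(1R,2S,5R)-menthyloxy]furan-2(5H)-one | O=C1O[C@@H](O[C@@H]2C[C@H](C)CC[C@H]2C(C)C)C(Br)=C1Br
F6 | step 3 | (5R)-3-bromo-5-[(1R,2S,5R)-menthyloxy]-4-[2-oxo-2-(2,6,6-trimethylcyclohex-1-en-1-yl)ethyl]furan-2(5H)-one | O=C1O[C@@H](O[C@@H]2C[C@H](C)CC[C@H]2C(C)C)C(CC(=O)C2=C(C)CCCC2(C)C)=C1Br
F7 | step 8 | 6β-(diethoxyphosphoryl)acetate of 12 | CCOP(=O)(OCC)CC(=O)O[C@@H]1C=C3[C@@](OCc4ccc(OC)cc4)(C(=O)O[C@H]3O[C@@H]4C[C@H](C)CC[C@H]4C(C)C)[C@@]2(C)CCCC(C)(C)[C@H]12
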